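**Retrosynthetic overview**

1. The target is disconnected (after debenzylation and aryl mesylate cleavage) at the interflavan bond C4(upper)–C8(lower): TiCl4 coupling of a C4 glycol ether of protected epiafzelechin with tetra-O-benzyl-epicatechin, whose rings D, E and F come intact from natural (−)-epicatechin.
2. Upper ring C is not closed as a pyran. It comes from a 2,3-dihydrobenzofuran (ring atoms O1, C3, C4, C4a, C8a; C2 exocyclic, carrying ring B and a sulfonate) by a 1,2-shift of O1 from C3 to C2 through an O1-bridged oxiranium ion, with water entering at C3.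
3. Enabling feature: in ring C the ether oxygen O1 on C2 and the hydroxyl oxygen on C3 are vicinal, so O1 can be placed on C3 and moved to C2 by neighbouring-group participation. The double inversion turns a threo carbinol into the 2,3-cis (2R,3R) pattern, and the 4'-phenol of ring B is masked as a mesylate so that C2 cannot ionize freely.
4. The dihydrobenzofuran comes from the Shi epoxide of an (E)-1,3-diarylpropene (5-exo phenoxide opening, then Mitsunobu inversion); the alkene comes from Friedel–Crafts cinnamylation of 3,5-bis(benzyloxy)phenol.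
5. Ring order: rings A and B from building blocks → dihydrofuran ring (step 6) → ring C by expansion (step 9) → C4 activation and union with the D/E/F unit (steps 10 and 12) → deprotection.

Key step: step 9

Remark: the name is read as the SMILES shows, that is, an upper (2R,3R,4R)-epiafzelechin unit bonded through C4 to C8 of (2R,3R)-epicatechin.

**Route**

Step 1
Reactants: 1 methyl (2E)-3-(4-hydroxyphenyl)prop-2-enoate
Product: 2 methyl (2E)-3-[4-(methylsulfonyloxy)phenyl]prop-2-enoate
Conditions: MsCl, Et3N, CH2Cl2, 0 °C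
Reagents that add atoms: methanesulfonyl chloride, CS(=O)(=O)Cl
Why: O-sulfonylation of the phenol should be clean, and the mesylate is chosen as an electron-withdrawing phenol mask that later keeps the benzylic carbon from ionizing freely.

Step 2
Reactants: 2 methyl (2E)-3-[4-(methylsulfonyloxy)phenyl]prop-2-enoate
Product: 3 4-[(1E)-3-hydroxyprop-1-en-1-yl]phenyl methanesulfonate
Conditions: i-Bu2AlH, CH2Cl2, −78 °C
Reagents that add atoms: none
Why: 1,2-reduction of the unsaturated ester by the aluminium hydride at low temperature should give the allylic alcohol with the E-alkene and the aryl mesylate untouched.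

Step 3
Reactants: 3 4-[(1E)-3-hydroxyprop-1-en-1-yl]phenyl methanesulfonate; 4 3,5-bis(benzyloxy)phenol
Product: 5 4-{(1E)-3-[2,4-bis(benzyloxy)-6-hydroxyphenyl]prop-1-en-1-yl}phenyl methanesulfonate
Conditions: H2SO4 on SiO2 (cat.), CH2Cl2, rt
Reagents that add atoms: none
Why: acid-promoted Friedel–Crafts allylation, in which the cinnamyl cation alkylates the phloroglucinol-type phenol ortho to the free hydroxyl at its unsubstituted terminus and the conjugated E-alkene is kept.

Step 4
Reactants: 5 4-{(1E)-3-[2,4-bis(benzyloxy)-6-hydroxyphenyl]prop-1-en-1-yl}phenyl methanesulfonate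
Product: 6 4-{(1E)-3-[2,4-bis(benzyloxy)-6-(triisopropylsilyloxy)phenyl]prop-1-en-1-yl}phenyl methanesulfonate
Conditions: i-Pr3SiCl, imidazole, DMF, rt
Reagents that add atoms: chlorotriisopropylsilane, CC(C)[Si](Cl)(C(C)C)C(C)C
Why: silyl ether formation protects the phenol from oxidation and from premature epoxide opening under the basic conditions of the next step.

Step 5
Reactants: 6 4-{(1E)-3-[2,4-bis(benzyloxy)-6-(triisopropylsilyloxy)phenyl]prop-1-en-1-yl}phenyl methanesulfonate
Product: 7 4-{(2R,3R)-3-[2,4-bis(benzyloxy)-6-(triisopropylsilyloxy)benzyl]oxiran-2-yl}phenyl methanesulfonate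
Conditions: D-fructose-derived Shi ketone (0.3 equiv), KHSO5 (Oxone), K2CO3, Bu4NHSO4, MeCN–CH2(OMe)2/aq. Na2B4O7 buffer, 0 °C
Reagents that add atoms: potassium peroxymonosulfate, [K+].[O-]S(=O)(=O)OO
Why: Shi asymmetric epoxidation, in which the chiral dioxirane attacks the trans-disubstituted styrenyl alkene through the spiro transition state and should give the (R,R)-epoxide, as it does for trans-β-methylstyrene.

Step 6
Reactants: 7 4-{(2R,3R)-3-[2,4-bis(benzyloxy)-6-(triisopropylsilyloxy)benzyl]oxiran-2-yl}phenyl methanesulfonate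
Product: 9 4-{(R)-[(2S)-4,6-bis(benzyloxy)-2,3-dihydro-1-benzofuran-2-yl](hydroxy)methyl}phenyl methanesulfonate (erythro), via tetrabutylammonium phenoxide epoxide 8 (not isolated)
Conditions: Bu4NF, THF, 0 °C to 40 °C
Reagents that add atoms: none
Why: fluoride desilylation releases the phenoxide, which should open the epoxide by intramolecular 5-exo-tet attack at the non-benzylic carbon C3 with inversion (R to S) while C2 keeps its R configuration, the basic medium and the deactivated ring B disfavouring 6-endo attack.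

Step 7
Reactants: 9 4-{(R)-[(2S)-4,6-bis(benzyloxy)-2,3-dihydro-1-benzofuran-2-yl](hydroxy)methyl}phenyl methanesulfonate
Product: 10 (S)-[(2S)-4,6-bis(benzyloxy)-2,3-dihydro-1-benzofuran-2-yl][4-(methylsulfonyloxy)phenyl]methyl 4-nitrobenzoate (threo)
Conditions: 4-nitrobenzoic acid, PPh3, DIAD, THF, 0 °C to rt
Reagents that add atoms: 4-nitrobenzoic acid, O=C(O)c1ccc([N+](=O)[O-])cc1
Why: Mitsunobu inversion, in which SN2 displacement of the oxyphosphonium by the carboxylate inverts the carbinol carbon (R to S) and gives the threo relationship that a cis-oxiranium ion requires.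

Step 8
Reactants: 10 (S)-[(2S)-4,6-bis(benzyloxy)-2,3-dihydro-1-benzofuran-2-yl][4-(methylsulfonyloxy)phenyl]methyl 4-nitrobenzoate
Product: 11 4-{(S)-[(2S)-4,6-bis(benzyloxy)-2,3-dihydro-1-benzofuran-2-yl](hydroxy)methyl}phenyl methanesulfonate (threo)
Conditions: K2CO3 (cat.), MeOH–THF, 0 °C
Reagents that add atoms: none
Why: transesterification (methanolysis) of the activated 4-nitrobenzoate occurs at the acyl carbon with retention at the carbinol, and the aryl mesylate should survive cold carbonate.

Step 9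
Reactants: 11 4-{(S)-[(2S)-4,6-bis(benzyloxy)-2,3-dihydro-1-benzofuran-2-yl](hydroxy)methyl}phenyl methanesulfonate
Product: 14 4-[(2R,3R)-5,7-bis(benzyloxy)-3-hydroxy-3,4-dihydro-2H-chromen-2-yl]phenyl methanesulfonate, via chloromethanesulfonate ester 12 (not isolated), via aryloxiranium ion 13 (not isolated)
Conditions: (i) ClCH2SO2Cl, pyridine, CH2Cl2, 0 °C, cold aqueous wash; (ii) H2O–1,4-dioxane (1:1), 2,6-lutidine, 60 °C
Reagents that add atoms: water, O
Why: Proposed new method: the chloromethanesulfonate on the exocyclic benzylic carbon C2 is displaced from the rear by the ring ether oxygen O1 (3-exo-tet, inversion at C2) to give the O1-bridged oxiranium ion 13, and water then attacks the ring carbon C3 anti to O1 (inversion at C3), so that the O1–C3 bond of the five-membered ring is exchanged for an O1–C2 bond and six-membered ring C results with its free 3-hydroxyl. The closest known reaction types are the solvolytic or Zn(OAc)2-assisted ring expansion of 2-(1-sulfonyloxyalkyl)tetrahydrofurans to 3-oxygenated tetrahydropyrans through bicyclic oxiranium ions, the aziridinium ring expansion of prolinols to 3-hydroxypiperidines, and the acid-induced conversion of 2-(2-hydroxypropan-2-yl)-2,3-dihydrobenzofurans into 3-substituted 2,2-dimethylchromans; new here is an aryl ether oxygen acting at a secondary benzylic sulfonate with full stereospecificity. Ring C is not closed by a cyclization: the only closure is the transient three-membered oxiranium ring (3-exo-tet), and the pyran arises by endo opening of the shared O1–C3 bond of the bicyclo[3.1.0] cation. Both stereocenters are substrate-controlled by double inversion, C2 (S in 11) becoming 2R and C3 (S in 11) becoming 3R, so the threo carbinol should give the 2,3-cis flavan-3-ol. The step needs anchimeric rather than free-cation ionization and water capture at C3 rather than C2: the electron-withdrawing 4-mesyloxy group and the β-aryloxy substituent suppress the free benzylic cation (and with it hydride shift or elimination to a benzofuran), and capture at C2 only returns 11 with net retention for resubmission, whereas capture at C3 is irreversible and releases the strain of the bicycle into the six-membered ring.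

Step 10
Reactants: 14 4-[(2R,3R)-5,7-bis(benzyloxy)-3-hydroxy-3,4-dihydro-2H-chromen-2-yl]phenyl methanesulfonate
Product: 15 4-[(2R,3R,4S)-5,7-bis(benzyloxy)-3-hydroxy-4-(2-hydroxyethoxy)-3,4-dihydro-2H-chromen-2-yl]phenyl methanesulfonate
Conditions: DDQ, ethylene glycol, DMAP, CH2Cl2, rt
Reagents that add atoms: ethylene glycol, OCCO
Why: DDQ-mediated benzylic oxidation, in which hydride abstraction at C4 gives the cation stabilized by ring A and ethylene glycol traps it trans to the 3-hydroxyl (4β), the deactivated ring B protecting the C2–H bond.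

Step 11
Reactants: 16 (−)-epicatechin
Product: 17 5,7,3',4'-tetra-O-benzyl-(−)-epicatechin
Conditions: BnBr, K2CO3, DMF, 0 °C to rt
Reagents that add atoms: benzyl bromide, BrCc1ccccc1
Why: Williamson etherification of the four phenols (the aliphatic 3-hydroxyl is not deprotonated by carbonate) under cold, mild conditions should leave the 2R,3R configuration intact.

Step 12
Reactants: 15 4-[(2R,3R,4S)-5,7-bis(benzyloxy)-3-hydroxy-4-(2-hydroxyethoxy)-3,4-dihydro-2H-chromen-2-yl]phenyl methanesulfonate; 17 5,7,3',4'-tetra-O-benzyl-(−)-epicatechin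
Product: 18 5,7-di-O-benzyl-4'-O-methylsulfonyl-(−)-epiafzelechin-(4β→8)-5,7,3',4'-tetra-O-benzyl-(−)-epicatechin
Conditions: TiCl4 (1 equiv), 17 (4 equiv), CH2Cl2–THF, 0 °C to rt
Reagents that add atoms: none
Why: Lewis-acid-mediated Friedel–Crafts-type interflavan coupling, in which TiCl4 ionizes the C4 glycol ether and the excess nucleophile attacks the benzylic cation through its most nucleophilic position C8 from the β face, anti to the axial 3-hydroxyl of the 2,3-cis unit, which sets 4R (3,4-trans).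

Step 13
Reactants: 18 5,7-di-O-benzyl-4'-O-methylsulfonyl-(−)-epiafzelechin-(4β→8)-5,7,3',4'-tetra-O-benzyl-(−)-epicatechin
Product: 19 5,7-di-O-benzyl-(−)-epiafzelechin-(4β→8)-5,7,3',4'-tetra-O-benzyl-(−)-epicatechin
Conditions: LiN(i-Pr)2 (5 equiv), THF, −78 °C to 0 °C, then aq. NH4Cl
Reagents that add atoms: none
Why: base-induced cleavage of the aryl mesylate (α-deprotonation and E1cB loss of sulfene) frees the ring B phenol at low temperature, where the phenoxide should not open ring C through a quinone methide, so C2 is not epimerized.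

Step 14
Reactants: 19 5,7-di-O-benzyl-(−)-epiafzelechin-(4β→8)-5,7,3',4'-tetra-O-benzyl-(−)-epicatechin
Product: 20 (−)-epiafzelechin-(4β→8)-(−)-epicatechin
Conditions: H2 (1 atm), Pd(OH)2/C, THF–MeOH–H2O, rt
Reagents that add atoms: none
Why: catalytic hydrogenolysis of the six benzyl ethers under neutral conditions should leave the interflavan bond and all five stereocenters untouched.

**Compound list**

1 | methyl (2E)-3-(4-hydroxyphenyl)prop-2-enoate | COC(=O)/C=C/c1ccc(O)cc1 | starting material
2 | methyl (2E)-3-[4-(methylsulfonyloxy)phenyl]prop-2-enoate | COC(=O)/C=C/c1ccc(OS(C)(=O)=O)cc1 | intermediate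
3 | 4-[(1E)-3-hydroxyprop-1-en-1-yl]phenyl methanesulfonate | OC/C=C/c1ccc(OS(C)(=O)=O)cc1 | intermediate
4 | 3,5-bis(benzyloxy)phenol | Oc1cc(OCc2ccccc2)cc(OCc2ccccc2)c1 | starting material
5 | 4-{(1E)-3-[2,4-bis(benzyloxy)-6-hydroxyphenyl]prop-1-en-1-yl}phenyl methanesulfonate | CS(=O)(=O)Oc1ccc(/C=C/Cc2c(O)cc(OCc3ccccc3)cc2OCc2ccccc2)cc1 | intermediate
6 | 4-{(1E)-3-[2,4-bis(benzyloxy)-6-(triisopropylsilyloxy)phenyl]prop-1-en-1-yl}phenyl methanesulfonate | CS(=O)(=O)Oc1ccc(/C=C/Cc2c(O[Si](C(C)C)(C(C)C)C(C)C)cc(OCc3ccccc3)cc2OCc2ccccc2)cc1 | intermediate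
7 | 4-{(2R,3R)-3-[2,4-bis(benzyloxy)-6-(triisopropylsilyloxy)benzyl]oxiran-2-yl}phenyl methanesulfonate | CS(=O)(=O)Oc1ccc([C@H]2O[C@@H]2Cc2c(O[Si](C(C)C)(C(C)C)C(C)C)cc(OCc3ccccc3)cc2OCc2ccccc2)cc1 | intermediate
8 | tetrabutylammonium 3,5-bis(benzyloxy)-2-({(2R,3R)-3-[4-(methylsulfonyloxy)phenyl]oxiran-2-yl}methyl)phenoxide | CS(=O)(=O)Oc1ccc([C@H]2O[C@@H]2Cc2c([O-])cc(OCc3ccccc3)cc2OCc2ccccc2)cc1.CCCC[N+](CCCC)(CCCC)CCCC | intermediate (not isolated)
9 | 4-{(R)-[(2S)-4,6-bis(benzyloxy)-2,3-dihydro-1-benzofuran-2-yl](hydroxy)methyl}phenyl methanesulfonate (erythro) | CS(=O)(=O)Oc1ccc([C@@H](O)[C@@H]2Cc3c(OCc4ccccc4)cc(OCc4ccccc4)cc3O2)cc1 | intermediate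
10 | (S)-[(2S)-4,6-bis(benzyloxy)-2,3-dihydro-1-benzofuran-2-yl][4-(methylsulfonyloxy)phenyl]methyl 4-nitrobenzoate (threo) | CS(=O)(=O)Oc1ccc([C@H](OC(=O)c2ccc([N+](=O)[O-])cc2)[C@@H]2Cc3c(OCc4ccccc4)cc(OCc4ccccc4)cc3O2)cc1 | intermediate
11 | 4-{(S)-[(2S)-4,6-bis(benzyloxy)-2,3-dihydro-1-benzofuran-2-yl](hydroxy)methyl}phenyl methanesulfonate (threo) | CS(=O)(=O)Oc1ccc([C@H](O)[C@@H]2Cc3c(OCc4ccccc4)cc(OCc4ccccc4)cc3O2)cc1 | intermediate
12 | (S)-[(2S)-4,6-bis(benzyloxy)-2,3-dihydro-1-benzofuran-2-yl][4-(methylsulfonyloxy)phenyl]methyl chloromethanesulfonate | CS(=O)(=O)Oc1ccc([C@H](OS(=O)(=O)CCl)[C@@H]2Cc3c(OCc4ccccc4)cc(OCc4ccccc4)cc3O2)cc1 | intermediate (not isolated)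
13 | O1-bridged oxiranium ion (O1 bonded to C8a, C2 and C3; 2R,3S; aryl and C4 cis on the three-membered ring), chloromethanesulfonate salt | CS(=O)(=O)Oc1ccc([C@@H]2[C@@H]3Cc4c(OCc5ccccc5)cc(OCc5ccccc5)cc4[O+]23)cc1.[O-]S(=O)(=O)CCl | intermediate (not isolated)
14 | 4-[(2R,3R)-5,7-bis(benzyloxy)-3-hydroxy-3,4-dihydro-2H-chromen-2-yl]phenyl methanesulfonate | CS(=O)(=O)Oc1ccc([C@H]2Oc3cc(OCc4ccccc4)cc(OCc4ccccc4)c3C[C@H]2O)cc1 | intermediate
15 | 4-[(2R,3R,4S)-5,7-bis(benzyloxy)-3-hydroxy-4-(2-hydroxyethoxy)-3,4-dihydro-2H-chromen-2-yl]phenyl methanesulfonate | CS(=O)(=O)Oc1ccc([C@H]2Oc3cc(OCc4ccccc4)cc(OCc4ccccc4)c3[C@H](OCCO)[C@H]2O)cc1 | intermediate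
16 | (−)-epicatechin, (2R,3R) | Oc1cc(O)c2c(c1)O[C@H](c1ccc(O)c(O)c1)[C@H](O)C2 | starting material
17 | 5,7,3',4'-tetra-O-benzyl-(−)-epicatechin | c1ccccc1COc1cc(OCc2ccccc2)c2c(c1)O[C@H](c1ccc(OCc3ccccc3)c(OCc3ccccc3)c1)[C@H](O)C2 | intermediate
18 | 5,7-di-O-benzyl-4'-O-methylsulfonyl-(−)-epiafzelechin-(4β→8)-5,7,3',4'-tetra-O-benzyl-(−)-epicatechin | CS(=O)(=O)Oc1ccc([C@H]2Oc3cc(OCc4ccccc4)cc(OCc4ccccc4)c3[C@H](c3c(OCc4ccccc4)cc(OCc4ccccc4)c4c3O[C@H](c3ccc(OCc5ccccc5)c(OCc5ccccc5)c3)[C@H](O)C4)[C@H]2O)cc1 | intermediate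
19 | 5,7-di-O-benzyl-(−)-epiafzelechin-(4β→8)-5,7,3',4'-tetra-O-benzyl-(−)-epicatechin | Oc1ccc([C@H]2Oc3cc(OCc4ccccc4)cc(OCc4ccccc4)c3[C@H](c3c(OCc4ccccc4)cc(OCc4ccccc4)c4c3O[C@H](c3ccc(OCc5ccccc5)c(OCc5ccccc5)c3)[C@H](O)C4)[C@H]2O)cc1 | intermediate
20 | (−)-epiafzelechin-(4β→8)-(−)-epicatechin | Oc1ccc([C@H]2Oc3cc(O)cc(O)c3[C@H](c3c(O)cc(O)c4c3O[C@H](c3ccc(O)c(O)c3)[C@H](O)C4)[C@H]2O)cc1 | target

**Step count and risks**

Total step count: 14. Longest linear sequence: 13 steps (steps 1 to 10 and 12 to 14, from compound 1).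

The three steps most likely to fail:

1. Step 9 (proposed ring expansion). The aryl ether oxygen may participate too slowly, because the aryl group must sit on the concave face of the bicyclic cation. Water would then displace the sulfonate directly, the oxiranium ion would be captured at the benzylic carbon, or the benzylic position would ionize freely with hydride shift and aromatization to a benzofuran. Fallback (sets out from 6, returns at 14; ring C is closed directly by known chemistry): 6 is epoxidized with the enantiomeric, L-fructose-derived Shi ketone to the (2S,3S)-epoxide 4-{(2S,3S)-3-[2,4-bis(benzyloxy)-6-(triisopropylsilyloxy)benzyl]oxiran-2-yl}phenyl methanesulfonate F1. Desilylation with Bu4NF buffered by AcOH gives the neutral phenol 4-{(2S,3S)-3-[2,4-bis(benzyloxy)-6-hydroxybenzyl]oxiran-2-yl}phenyl methanesulfonate F2. Camphorsulfonic acid in CH2Cl2 then effects 6-endo opening at the benzylic carbon with inversion to the 2,3-trans alcohol 4-[(2R,3S)-5,7-bis(benzyloxy)-3-hydroxy-3,4-dihydro-2H-chromen-2-yl]phenyl methanesulfonate F3. Dess–Martin oxidation gives the ketone 4-[(2R)-5,7-bis(benzyloxy)-3-oxo-3,4-dihydro-2H-chromen-2-yl]phenyl methanesulfonate F4, and reduction with LiBH(s-Bu)3 in THF at −78 °C (hydride anti to the 2-aryl group) should give the 2,3-cis alcohol 14.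

2. Step 7 (Mitsunobu inversion). Inversion at the hindered benzylic carbinol may be incomplete, through participation of the ring oxygen (retention) or through elimination. Fallback (sets out from 9, returns at 11): 9 is oxidized with Dess–Martin periodinane to the ketone 4-{[(2S)-4,6-bis(benzyloxy)-2,3-dihydro-1-benzofuran-2-yl]carbonyl}phenyl methanesulfonate F5, kept cold to avoid enolization. Reduction with the non-chelating LiBH(s-Bu)3 in THF at −78 °C under Felkin–Anh polar control (aryloxy group anti to the incoming hydride) should then give the threo alcohol 11.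

3. Step 12 (interflavan coupling). The hard Lewis acid may cause over-condensation (self-coupling of the electrophile, further chain growth on the product) and competing alkylation of the nucleophile at C6. Fallback (sets out from 15, returns at 18): thiolysis of 15 with benzyl mercaptan and BF3·OEt2 gives the bench-stable thioether 4-[(2R,3S,4S)-5,7-bis(benzyloxy)-4-(benzylsulfanyl)-3-hydroxy-3,4-dihydro-2H-chromen-2-yl]phenyl methanesulfonate F6. It is added slowly to 17 and AgBF4 in THF at 0 °C, so that thiophilic activation generates the C4 cation at low stationary concentration and gives 18.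

**Further compounds**

F1 | step 9 | 4-{(2S,3S)-3-[2,4-bis(benzyloxy)-6-(triisopropylsilyloxy)benzyl]oxiran-2-yl}phenyl methanesulfonate | CS(=O)(=O)Oc1ccc([C@@H]2O[C@H]2Cc2c(O[Si](C(C)C)(C(C)C)C(C)C)cc(OCc3ccccc3)cc2OCc2ccccc2)cc1
F2 | step 9 | 4-{(2S,3S)-3-[2,4-bis(benzyloxy)-6-hydroxybenzyl]oxiran-2-yl}phenyl methanesulfonate | CS(=O)(=O)Oc1ccc([C@@H]2O[C@H]2Cc2c(O)cc(OCc3ccccc3)cc2OCc2ccccc2)cc1
F3 | step 9 | 4-[(2R,3S)-5,7-bis(benzyloxy)-3-hydroxy-3,4-dihydro-2H-chromen-2-yl]phenyl methanesulfonate | CS(=O)(=O)Oc1ccc([C@H]2Oc3cc(OCc4ccccc4)cc(OCc4ccccc4)c3C[C@@H]2O)cc1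
F4 | step 9 | 4-[(2R)-5,7-bis(benzyloxy)-3-oxo-3,4-dihydro-2H-chromen-2-yl]phenyl methanesulfonate | CS(=O)(=O)Oc1ccc([C@H]2Oc3cc(OCc4ccccc4)cc(OCc4ccccc4)c3CC2=O)cc1
F5 | step 7 | 4-{[(2S)-4,6-bis(benzyloxy)-2,3-dihydro-1-benzofuran-2-yl]carbonyl}phenyl methanesulfonate | CS(=O)(=O)Oc1ccc(C(=O)[C@@H]2Cc3c(OCc4ccccc4)cc(OCc4ccccc4)cc3O2)cc1
F6 | step 12 | 4-[(2R,3S,4S)-5,7-bis(benzyloxy)-4-(benzylsulfanyl)-3-hydroxy-3,4-dihydro-2H-chromen-2-yl]phenyl methanesulfonate | CS(=O)(=O)Oc1ccc([C@H]2Oc3cc(OCc4ccccc4)cc(OCc4ccccc4)c3[C@H](SCc3ccccc3)[C@H]2O)cc1
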